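The furofuran is cut back to a 3-diazo-oxan-4-one. The oxolane carrying the syringyl group (ring O, syringyl CH, both ring-fusion CH, ring CH2) arises by photochemical Wolff ring contraction of this six-membered ring: C5 shifts from the carbonyl carbon C4 to the diazo carbon C3, and the extruded C4 becomes a ketene carbon on the ring-fusion carbon next to the syringyl CH, exactly where the target holds the OCH2 carbon of the second ring. The neighbouring benzylic hydroxyl traps it, so one operation gives the oxolane, the second ring as a lactone and the cis fusion. The diazo ketone comes from an asymmetric hetero-Diels–Alder adduct of silylated syringaldehyde and a reductive aldol with O-allylvanillin.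

Key step: step 5

Remark: the (R,R) catalyst in step 2 is assigned to the 2R ketone by analogy with simple aryl aldehydes; should the first batch prove 2S, the mirror-image catalyst is used and nothing else changes.

Step 1
Reactants: 1 syringaldehyde
Product: 2 4-(tert-butyldimethylsilyloxy)-3,5-dimethoxybenzaldehyde
Conditions: t-BuMe2SiCl, imidazole, DMF, rt
Reagents that add atoms: tert-butyldimethylsilyl chloride CC(C)(C)[Si](C)(C)Cl
Why: Silylation of the phenol masks the only acidic proton of the syringyl unit with a group that should survive hydride, amide base, light and mild acid and leave with fluoride at the end.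

Step 2
Reactants: 2 4-(tert-butyldimethylsilyloxy)-3,5-dimethoxybenzaldehyde; 3 Danishefsky's diene
Product: 5 (R)-2-[4-(tert-butyldimethylsilyloxy)-3,5-dimethoxyphenyl]-2,3-dihydro-4H-pyran-4-one, via Diels–Alder cycloadduct 4 (not isolated)
Conditions: (R,R)-(salen)CrBF4 (2 mol %), 4 Å MS, t-BuOMe, −30 °C; then CF3CO2H, CH2Cl2, 0 °C
Reagents that add atoms: none
Why: Catalytic asymmetric hetero-Diels–Alder reaction in which the chiral chromium Lewis acid binds the unhindered aldehyde and shields one face, so that C2 is set by the catalyst, and acid then removes the silyl group and methanol to unveil the enone.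

Step 3
Reactants: 5 (R)-2-[4-(tert-butyldimethylsilyloxy)-3,5-dimethoxyphenyl]-2,3-dihydro-4H-pyran-4-one; 6 4-(allyloxy)-3-methoxybenzaldehyde
Product: 8 (2R,5S)-5-[(R)-(4-allyloxy-3-methoxyphenyl)(trimethylsilyloxy)methyl]-2-[4-(tert-butyldimethylsilyloxy)-3,5-dimethoxyphenyl]oxan-4-one, via lithium enolate 7 (not isolated)
Conditions: LiBH(s-Bu)3, THF, −78 °C; then 6, −78 to −20 °C; then Me3SiCl, Et3N, −20 to 0 °C
Reagents that add atoms: chlorotrimethylsilane C[Si](C)(C)Cl
Why: Conjugate reduction–aldol (reductive aldol) in which 1,4-hydride addition gives the C4–C5 enolate regiospecifically, the ring-locked E enolate adds to the aldehyde through a Zimmerman–Traxler chair to give the anti carbinol, and the aldolate is left to equilibrate by retro-aldol/aldol to the diequatorial 2,5-trans oxanone before it is silylated.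

Step 4
Reactants: 8 (2R,5S)-5-[(R)-(4-allyloxy-3-methoxyphenyl)(trimethylsilyloxy)methyl]-2-[4-(tert-butyldimethylsilyloxy)-3,5-dimethoxyphenyl]oxan-4-one
Product: 11 (2S,5S)-5-[(R)-(4-allyloxy-3-methoxyphenyl)(hydroxy)methyl]-3-diazo-2-[4-(tert-butyldimethylsilyloxy)-3,5-dimethoxyphenyl]oxan-4-one, via trifluoroacetyl ketone 9 (not isolated), via silylated diazo ketone 10 (not isolated)
Conditions: LiN(SiMe3)2, THF, −78 °C, then CF3CO2CH2CF3; MsN3, Et3N, H2O (1 equiv), MeCN, rt; then PPTS, MeOH, 0 °C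
Reagents that add atoms: methanesulfonyl azide CS(=O)(=O)N=[N+]=[N-]
Why: Deacylative (detrifluoroacetylative) Regitz-type diazo transfer, in which kinetic deprotonation takes the only CH2 next to the ketone (C3, C5 being a hindered CH), the trifluoroacetyl group activates C3 for transfer and leaves with the sulfonamide, and mild acidic methanolysis frees the carbinol without touching a stereocentre (the C2 descriptor changes by priority only).

Step 5
Reactants: 11 (2S,5S)-5-[(R)-(4-allyloxy-3-methoxyphenyl)(hydroxy)methyl]-3-diazo-2-[4-(tert-butyldimethylsilyloxy)-3,5-dimethoxyphenyl]oxan-4-one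
Product: 13 (3R,3aS,6R,6aR)-3-(4-allyloxy-3-methoxyphenyl)-6-[4-(tert-butyldimethylsilyloxy)-3,5-dimethoxyphenyl]tetrahydro-1H,3H-furo[3,4-c]furan-1-one, via oxolanylidene ketene 12 (not isolated)
Conditions: hν (365 nm), THF (0.01 M), rt
Reagents that add atoms: none
Why: Irradiation of the cyclic diazo ketone, which is locked s-cis, should expel N2 with concerted 1,2-shift of C5 from the carbonyl carbon C4 to C3 (Wolff rearrangement), so the six-membered oxanone contracts to the oxolane and C4 becomes an exocyclic ketene carbon on C3. The closest known reaction type is the photochemical ring contraction of 2-diazocyclohexanones and 3-diazochroman-4-ones with capture of the ketene by an alcohol. The oxolane is formed by ring contraction and not by cyclisation, and the lactone ring then closes by 5-exo addition of the benzylic hydroxyl oxygen to the ketene carbonyl carbon. C5 migrates with retention, so the 2,5-trans relation set in step 3 becomes the trans relation between the syringyl-bearing carbon and the carbinol-bearing ring-fusion carbon; the new ring-fusion stereocentre (old C3) is set when the lactone enol tautomerises, because only the cis-fused bicyclo[3.3.0] lactone is attainable. The step needs the Wolff shift to outrun carbene 1,2-hydride shift from C2 and O–H insertion, which the s-cis geometry and direct irradiation without a metal should secure, and high dilution should keep ketene capture intramolecular.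

Step 6
Reactants: 13 (3R,3aS,6R,6aR)-3-(4-allyloxy-3-methoxyphenyl)-6-[4-(tert-butyldimethylsilyloxy)-3,5-dimethoxyphenyl]tetrahydro-1H,3H-furo[3,4-c]furan-1-one
Product: 14 [(2R,3S,4S)-4-[(R)-(4-allyloxy-3-methoxyphenyl)(hydroxy)methyl]-2-[4-(tert-butyldimethylsilyloxy)-3,5-dimethoxyphenyl]oxolan-3-yl]methanol
Conditions: LiBH4, THF, 0 °C to rt; then aq. NH4Cl
Reagents that add atoms: none
Why: Hydride reduction of the lactone to the 1,4-diol, which leaves the aryl silyl ether, the allyl ether and all four stereocentres untouched.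

Step 7
Reactants: 14 [(2R,3S,4S)-4-[(R)-(4-allyloxy-3-methoxyphenyl)(hydroxy)methyl]-2-[4-(tert-butyldimethylsilyloxy)-3,5-dimethoxyphenyl]oxolan-3-yl]methanol
Product: 16 (1R,3aS,4R,6aS)-1-(4-allyloxy-3-methoxyphenyl)-4-[4-(tert-butyldimethylsilyloxy)-3,5-dimethoxyphenyl]tetrahydro-1H,3H-furo[3,4-c]furan, via primary mesylate 15 (not isolated)
Conditions: MsCl (1.1 equiv), Et3N, CH2Cl2, 0 °C to rt
Reagents that add atoms: none
Why: Selective sulfonylation of the primary hydroxyl followed by intramolecular Williamson etherification (5-exo-tet) by the benzylic hydroxyl closes the second oxolane without breaking the carbinol C–O bond, so the guaiacyl-type aryl group stays exo.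

Step 8
Reactants: 16 (1R,3aS,4R,6aS)-1-(4-allyloxy-3-methoxyphenyl)-4-[4-(tert-butyldimethylsilyloxy)-3,5-dimethoxyphenyl]tetrahydro-1H,3H-furo[3,4-c]furan
Product: 17 4-{(1R,3aS,4R,6aS)-4-[4-(tert-butyldimethylsilyloxy)-3,5-dimethoxyphenyl]tetrahydro-1H,3H-furo[3,4-c]furan-1-yl}-2-methoxyphenol
Conditions: Pd(PPh3)4 (5 mol %), morpholine, THF, rt
Reagents that add atoms: none
Why: Tsuji–Trost deallylation, in which the palladium catalyst ionises the allyl aryl ether and morpholine takes the allyl group under neutral conditions that spare the silyl ether and the dibenzylic ethers.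

Step 9
Reactants: 17 4-{(1R,3aS,4R,6aS)-4-[4-(tert-butyldimethylsilyloxy)-3,5-dimethoxyphenyl]tetrahydro-1H,3H-furo[3,4-c]furan-1-yl}-2-methoxyphenol; 18 (R)-4-benzyl-3-(chloroacetyl)oxazolidin-2-one
Product: 19 (R)-4-benzyl-3-{2-[4-((1R,3aS,4R,6aS)-4-(4-(tert-butyldimethylsilyloxy)-3,5-dimethoxyphenyl)tetrahydro-1H,3H-furo[3,4-c]furan-1-yl)-2-methoxyphenoxy]acetyl}oxazolidin-2-one
Conditions: K2CO3, acetone, rt
Reagents that add atoms: none
Why: Williamson O-alkylation of the single free phenol with the activated primary α-chloro imide, which forms the aryl ether bond at a carbon that is not yet a stereocentre.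

Step 10
Reactants: 19 (R)-4-benzyl-3-{2-[4-((1R,3aS,4R,6aS)-4-(4-(tert-butyldimethylsilyloxy)-3,5-dimethoxyphenyl)tetrahydro-1H,3H-furo[3,4-c]furan-1-yl)-2-methoxyphenoxy]acetyl}oxazolidin-2-one; 20 vanillin acetate
Product: 22 (R)-4-benzyl-3-[(2R,3S)-3-(4-acetoxy-3-methoxyphenyl)-3-hydroxy-2-(aryloxy)propanoyl]oxazolidin-2-one (aryloxy = the phenoxy group of 17), via boron Z-enolate 21 (not isolated)
Conditions: n-Bu2BOTf, i-Pr2NEt, CH2Cl2, −78 to 0 °C; then 20, −78 to 0 °C; then pH 7 buffer, MeOH, H2O2, 0 °C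
Reagents that add atoms: none
Why: Evans syn-aldol reaction of the glycolate-type imide, in which the Z boron enolate reacts through a Zimmerman–Traxler chair on the face left open by the (R)-benzyl auxiliary to give the (2R,3S) adduct, which is the threo relationship of the side chain.

Step 11
Reactants: 22 (R)-4-benzyl-3-[(2R,3S)-3-(4-acetoxy-3-methoxyphenyl)-3-hydroxy-2-(aryloxy)propanoyl]oxazolidin-2-one
Product: 23 (1S,2S)-1-(4-hydroxy-3-methoxyphenyl)-2-{4-[(1R,3aS,4R,6aS)-4-(4-(tert-butyldimethylsilyloxy)-3,5-dimethoxyphenyl)tetrahydro-1H,3H-furo[3,4-c]furan-1-yl]-2-methoxyphenoxy}propane-1,3-diol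
Conditions: LiBH4 (excess), H2O (1 equiv), THF, 0 °C; then aq. NH4Cl
Reagents that add atoms: none
Why: Reductive cleavage of the N-acyl oxazolidinone to the primary alcohol, with the aryl acetate reduced off in the same operation and neither side-chain stereocentre touched (the C2 descriptor changes by priority only).

Step 12
Reactants: 23 (1S,2S)-1-(4-hydroxy-3-methoxyphenyl)-2-{4-[(1R,3aS,4R,6aS)-4-(4-(tert-butyldimethylsilyloxy)-3,5-dimethoxyphenyl)tetrahydro-1H,3H-furo[3,4-c]furan-1-yl]-2-methoxyphenoxy}propane-1,3-diol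
Product: 24 (1S,2S)-1-(4-hydroxy-3-methoxyphenyl)-2-{4-[(1R,3aS,4R,6aS)-4-(4-hydroxy-3,5-dimethoxyphenyl)tetrahydro-1H,3H-furo[3,4-c]furan-1-yl]-2-methoxyphenoxy}propane-1,3-diol (CNP0255927.3)
Conditions: Bu4NF, AcOH, THF, 0 °C
Reagents that add atoms: none
Why: Fluoride-induced cleavage of the aryl silyl ether, buffered with acetic acid so that the p-hydroxybenzylic alcohol and the benzylic ethers should not ionise.

Compound list

1 | syringaldehyde (4-hydroxy-3,5-dimethoxybenzaldehyde) | COc1cc(C=O)cc(OC)c1O | starting material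
2 | 4-(tert-butyldimethylsilyloxy)-3,5-dimethoxybenzaldehyde | COc1cc(C=O)cc(OC)c1O[Si](C)(C)C(C)(C)C | intermediate
3 | Danishefsky's diene, (E)-1-methoxy-3-(trimethylsilyloxy)buta-1,3-diene | CO/C=C/C(=C)O[Si](C)(C)C | starting material
4 | (2R)-2-aryl-6-methoxy-4-(trimethylsilyloxy)-3,6-dihydro-2H-pyran, Diels–Alder cycloadduct, both C6 epimers | COC1C=C(O[Si](C)(C)C)C[C@H](c2cc(OC)c(O[Si](C)(C)C(C)(C)C)c(OC)c2)O1 | intermediate
5 | (R)-2-[4-(tert-butyldimethylsilyloxy)-3,5-dimethoxyphenyl]-2,3-dihydro-4H-pyran-4-one | O=C1C[C@H](c2cc(OC)c(O[Si](C)(C)C(C)(C)C)c(OC)c2)OC=C1 | intermediate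
6 | 4-(allyloxy)-3-methoxybenzaldehyde (O-allylvanillin) | C=CCOc1ccc(C=O)cc1OC | starting material
7 | lithium enolate of the saturated oxanone (C4–C5 enolate, 2R) | [Li+].[O-]C1=CCO[C@@H](c2cc(OC)c(O[Si](C)(C)C(C)(C)C)c(OC)c2)C1 | intermediate
8 | (2R,5S)-5-[(R)-(4-allyloxy-3-methoxyphenyl)(trimethylsilyloxy)methyl]-2-[4-(tert-butyldimethylsilyloxy)-3,5-dimethoxyphenyl]oxan-4-one (2,5-trans, anti aldol) | O=C1C[C@H](c2cc(OC)c(O[Si](C)(C)C(C)(C)C)c(OC)c2)OC[C@H]1[C@@H](O[Si](C)(C)C)c1ccc(OCC=C)c(OC)c1 | intermediate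
9 | 3-(trifluoroacetyl) derivative of 8 (C3 epimers or enol) | O=C1C(C(=O)C(F)(F)F)[C@H](c2cc(OC)c(O[Si](C)(C)C(C)(C)C)c(OC)c2)OC[C@H]1[C@@H](O[Si](C)(C)C)c1ccc(OCC=C)c(OC)c1 | intermediate
10 | 3-diazo derivative of 8 (trimethylsilyl ether still in place) | O=C1C(=[N+]=[N-])[C@H](c2cc(OC)c(O[Si](C)(C)C(C)(C)C)c(OC)c2)OC[C@H]1[C@@H](O[Si](C)(C)C)c1ccc(OCC=C)c(OC)c1 | intermediate
11 | (2S,5S)-5-[(R)-(4-allyloxy-3-methoxyphenyl)(hydroxy)methyl]-3-diazo-2-[4-(tert-butyldimethylsilyloxy)-3,5-dimethoxyphenyl]oxan-4-one (same spatial arrangement as 8) | O=C1C(=[N+]=[N-])[C@H](c2cc(OC)c(O[Si](C)(C)C(C)(C)C)c(OC)c2)OC[C@H]1[C@@H](O)c1ccc(OCC=C)c(OC)c1 | intermediate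
12 | ring-contracted ketene: 2-aryl-4-[(R)-aryl(hydroxy)methyl]oxolan-3-ylidene ketene | O=C=C1[C@H](c2cc(OC)c(O[Si](C)(C)C(C)(C)C)c(OC)c2)OC[C@H]1[C@@H](O)c1ccc(OCC=C)c(OC)c1 | intermediate
13 | (3R,3aS,6R,6aR)-3-(4-allyloxy-3-methoxyphenyl)-6-[4-(tert-butyldimethylsilyloxy)-3,5-dimethoxyphenyl]tetrahydro-1H,3H-furo[3,4-c]furan-1-one (cis-fused, both aryl groups exo) | C=CCOc1ccc([C@@H]2OC(=O)[C@@H]3[C@H]2CO[C@H]3c2cc(OC)c(O[Si](C)(C)C(C)(C)C)c(OC)c2)cc1OC | intermediate
14 | [(2R,3S,4S)-4-[(R)-(4-allyloxy-3-methoxyphenyl)(hydroxy)methyl]-2-[4-(tert-butyldimethylsilyloxy)-3,5-dimethoxyphenyl]oxolan-3-yl]methanol | C=CCOc1ccc([C@H](O)[C@@H]2CO[C@@H](c3cc(OC)c(O[Si](C)(C)C(C)(C)C)c(OC)c3)[C@@H]2CO)cc1OC | intermediate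
15 | primary methanesulfonate of diol 14 | C=CCOc1ccc([C@H](O)[C@@H]2CO[C@@H](c3cc(OC)c(O[Si](C)(C)C(C)(C)C)c(OC)c3)[C@@H]2COS(C)(=O)=O)cc1OC | intermediate
16 | (1R,3aS,4R,6aS)-1-(4-allyloxy-3-methoxyphenyl)-4-[4-(tert-butyldimethylsilyloxy)-3,5-dimethoxyphenyl]tetrahydro-1H,3H-furo[3,4-c]furan | C=CCOc1ccc([C@@H]2OC[C@@H]3[C@H]2CO[C@H]3c2cc(OC)c(O[Si](C)(C)C(C)(C)C)c(OC)c2)cc1OC | intermediate
17 | 4-{(1R,3aS,4R,6aS)-4-[4-(tert-butyldimethylsilyloxy)-3,5-dimethoxyphenyl]tetrahydro-1H,3H-furo[3,4-c]furan-1-yl}-2-methoxyphenol | COc1cc([C@@H]2OC[C@@H]3[C@H]2CO[C@H]3c2cc(OC)c(O[Si](C)(C)C(C)(C)C)c(OC)c2)ccc1O | intermediate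
18 | (R)-4-benzyl-3-(chloroacetyl)oxazolidin-2-one | O=C(CCl)N1[C@H](Cc2ccccc2)COC1=O | starting material
19 | (R)-4-benzyl-3-(aryloxyacetyl)oxazolidin-2-one, aryloxy = phenoxy group of 17 | O=C(COc1ccc([C@@H]2OC[C@@H]3[C@H]2CO[C@H]3c2cc(OC)c(O[Si](C)(C)C(C)(C)C)c(OC)c2)cc1OC)N1[C@H](Cc2ccccc2)COC1=O | intermediate
20 | vanillin acetate (4-acetoxy-3-methoxybenzaldehyde) | CC(=O)Oc1ccc(C=O)cc1OC | starting material
21 | di-n-butylboron Z-enolate of 19 | CCCCB(CCCC)O/C(=C\Oc1ccc([C@@H]2OC[C@@H]3[C@H]2CO[C@H]3c2cc(OC)c(O[Si](C)(C)C(C)(C)C)c(OC)c2)cc1OC)N1[C@H](Cc2ccccc2)COC1=O | intermediate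
22 | (R)-4-benzyl-3-[(2R,3S)-3-(4-acetoxy-3-methoxyphenyl)-3-hydroxy-2-(aryloxy)propanoyl]oxazolidin-2-one, aryloxy = phenoxy group of 17 | CC(=O)Oc1ccc([C@H](O)[C@H](C(=O)N2[C@H](Cc3ccccc3)COC2=O)Oc2ccc([C@@H]3OC[C@@H]4[C@H]3CO[C@H]4c3cc(OC)c(O[Si](C)(C)C(C)(C)C)c(OC)c3)cc2OC)cc1OC | intermediate
23 | (1S,2S)-1-(4-hydroxy-3-methoxyphenyl)-2-{4-[(1R,3aS,4R,6aS)-4-(4-(tert-butyldimethylsilyloxy)-3,5-dimethoxyphenyl)tetrahydro-1H,3H-furo[3,4-c]furan-1-yl]-2-methoxyphenoxy}propane-1,3-diol | COc1cc([C@H](O)[C@H](CO)Oc2ccc([C@@H]3OC[C@@H]4[C@H]3CO[C@H]4c3cc(OC)c(O[Si](C)(C)C(C)(C)C)c(OC)c3)cc2OC)ccc1O | intermediate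
24 | (1S,2S)-1-(4-hydroxy-3-methoxyphenyl)-2-{4-[(1R,3aS,4R,6aS)-4-(4-hydroxy-3,5-dimethoxyphenyl)tetrahydro-1H,3H-furo[3,4-c]furan-1-yl]-2-methoxyphenoxy}propane-1,3-diol | COc1cc([C@H](O)[C@H](CO)Oc2ccc([C@@H]3OC[C@@H]4[C@H]3CO[C@H]4c3cc(OC)c(O)c(OC)c3)cc2OC)ccc1O | target

Total step count: 12. Longest linear sequence: 12 steps (from syringaldehyde; 3, 6, 18 and 20 are purchased).

Steps most likely to fail

Step 3. What may go wrong: poor facial selectivity when the aldehyde attacks C5 of enolate 7, weak anti/syn control in the lithium aldol, and incomplete retro-aldol equilibration before silylation, so that ring or carbinol epimers are carried forward. The fallback sets out from 5 and comes back at 8. Enone 5 is reduced with LiBH(s-Bu)3 and protonated to give the saturated ketone (R)-2-[4-(tert-butyldimethylsilyloxy)-3,5-dimethoxyphenyl]oxan-4-one F1. Enolisation of F1 with (c-C6H11)2BCl and Et3N on the less hindered C5 side and addition of 6 at −78 °C should give, through the tight boron-bound chair, the free anti aldol (2R,5S)-5-[(R)-(4-allyloxy-3-methoxyphenyl)(hydroxy)methyl]-2-[4-(tert-butyldimethylsilyloxy)-3,5-dimethoxyphenyl]oxan-4-one F2, from which any C5 epimer is separated. Silylation of F2 with Me3SiCl and imidazole gives 8.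

Step 5. What may go wrong: the excited diazo ketone leaks into 1,2-hydride shift from C2 or insertion into the O–H bond instead of the Wolff shift, or the ketene is captured between molecules. The fallback sets out from 10 (isolated by leaving out the PPTS/MeOH treatment of step 4) and comes back at 13. Irradiation of 10 in methanol lets the solvent trap the ketene and gives the ring-contracted ester methyl (2R,4S)-4-[(R)-(4-allyloxy-3-methoxyphenyl)(trimethylsilyloxy)methyl]-2-[4-(tert-butyldimethylsilyloxy)-3,5-dimethoxyphenyl]oxolane-3-carboxylate F4 as a mixture at C3. PPTS in methanol frees the carbinol to give the hydroxy ester methyl (2R,4S)-4-[(R)-(4-allyloxy-3-methoxyphenyl)(hydroxy)methyl]-2-[4-(tert-butyldimethylsilyloxy)-3,5-dimethoxyphenyl]oxolane-3-carboxylate F5. Catalytic DBU in toluene then epimerises C3 and drives lactonisation of the cis isomer to 13.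

Step 4. What may go wrong: enolisation toward C5 with β-elimination of silanolate, or opening of the oxane from the C3 enolate by retro-oxa-Michael reaction, which would erode C2. The fallback sets out from 8 and comes back at 11, and activates C3 without a strong base. Heating 8 with tert-butoxybis(dimethylamino)methane (Bredereck's reagent) in toluene gives the enaminone, the (E)-3-[(dimethylamino)methylidene] derivative of 8 F3; only the CH2 at C3 can form it. Diazo transfer from MsN3 to F3 gives 10, and PPTS in methanol gives 11 as in step 4.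

Further compounds
F1 | step 3 | (R)-2-[4-(tert-butyldimethylsilyloxy)-3,5-dimethoxyphenyl]oxan-4-one | O=C1C[C@H](c2cc(OC)c(O[Si](C)(C)C(C)(C)C)c(OC)c2)OCC1
F2 | step 3 | (2R,5S)-5-[(R)-(4-allyloxy-3-methoxyphenyl)(hydroxy)methyl]-2-[4-(tert-butyldimethylsilyloxy)-3,5-dimethoxyphenyl]oxan-4-one | O=C1C[C@H](c2cc(OC)c(O[Si](C)(C)C(C)(C)C)c(OC)c2)OC[C@H]1[C@@H](O)c1ccc(OCC=C)c(OC)c1
F3 | step 4 | (E)-3-[(dimethylamino)methylidene] derivative of 8 | O=C1/C(=C/N(C)C)[C@H](c2cc(OC)c(O[Si](C)(C)C(C)(C)C)c(OC)c2)OC[C@H]1[C@@H](O[Si](C)(C)C)c1ccc(OCC=C)c(OC)c1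
F4 | step 5 | methyl (2R,4S)-4-[(R)-(4-allyloxy-3-methoxyphenyl)(trimethylsilyloxy)methyl]-2-[4-(tert-butyldimethylsilyloxy)-3,5-dimethoxyphenyl]oxolane-3-carboxylate, C3 epimers | COC(=O)C1[C@H](c2cc(OC)c(O[Si](C)(C)C(C)(C)C)c(OC)c2)OC[C@H]1[C@@H](O[Si](C)(C)C)c1ccc(OCC=C)c(OC)c1
F5 | step 5 | methyl (2R,4S)-4-[(R)-(4-allyloxy-3-methoxyphenyl)(hydroxy)methyl]-2-[4-(tert-butyldimethylsilyloxy)-3,5-dimethoxyphenyl]oxolane-3-carboxylate, C3 epimers | COC(=O)C1[C@H](c2cc(OC)c(O[Si](C)(C)C(C)(C)C)c(OC)c2)OC[C@H]1[C@@H](O)c1ccc(OCC=C)c(OC)c1
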